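The cyclohexane ring is cut at C1–C2 and C5–C6 (quinic acid numbering) into a two-carbon unit C6=C1, a 2-hydroxyacrylate held as a chiral methylene-dioxolanone, and a four-carbon unit C2–C5 taken from D-ribonolactone. The key step exploits the oxygen on C5 and the captodative C1: photoredox decarboxylation of an open-chain 5-chloro-4-O-silyl-2,3-O-isopropylidene-D-ribonate gives a C5 dioxolanyl radical that adds to C6, the C1 radical is reduced to an enolate, and this closes the ring on the C2 chloride. One operation forms both ring bonds and sets C5 and the quaternary C1. Acetonide removal, double acylation with acetyl-protected p-coumaroyl chloride and acid hydrolysis finish the synthesis.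

Key step: step 5

Assumption: ring carbons are numbered as in quinic acid (C1 bears OH and CO2H, C3 the free OH, C4 and C5 the two esters); 2,3-O-isopropylidene-D-ribono-1,4-lactone and (E)-4-acetoxycinnamic acid are taken as purchasable.

Step 1
Reactants: 1 (S)-lactic acid; 2 pivalaldehyde
Product: 3 (2S,5S)-2-tert-butyl-5-methyl-1,3-dioxolan-4-one (cis)
Conditions: TsOH·H2O (cat.), H2SO4 (cat.), pentane, reflux, Dean–Stark; recrystallise (Et2O–pentane, −75 °C)
Reagents that add atoms: none
Why: Acid-catalysed acetalisation of the α-hydroxy acid with azeotropic water removal should give the five-membered acylal, in which the lactate stereocentre directs tert-butyl cis to methyl so that the acetal carbon is S, and crystallisation removes the minor trans isomer.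

Step 2
Reactants: 3 (2S,5S)-2-tert-butyl-5-methyl-1,3-dioxolan-4-one
Product: 5 (S)-2-tert-butyl-5-methylene-1,3-dioxolan-4-one, via tertiary bromide 4 (not isolated)
Conditions: NBS, azobisisobutyronitrile (cat.), CCl4, reflux; filter; then DBU, Et2O, 0 °C → rt
Reagents that add atoms: none
Why: Wohl–Ziegler radical bromination at the captodative C5–H followed by E2 dehydrobromination of the tertiary bromide should give the exocyclic alkene, the acetal stereocentre being untouched and the former C5 centre no longer needed.

Step 3
Reactants: 6 2,3-O-isopropylidene-D-ribono-1,4-lactone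
Product: 7 5-chloro-5-deoxy-2,3-O-isopropylidene-D-ribono-1,4-lactone
Conditions: PPh3, N-chlorosuccinimide, THF, 0 °C → rt
Reagents that add atoms: N-chlorosuccinimide, O=C1CCC(=O)N1Cl
Why: Appel-type chlorination of the primary alcohol under neutral conditions should leave lactone and acetonide intact, and chloride is chosen as a leaving group that a carboxylate does not displace at room temperature whereas an enolate does.

Step 4
Reactants: 7 5-chloro-5-deoxy-2,3-O-isopropylidene-D-ribono-1,4-lactone
Product: 10 5-chloro-5-deoxy-2,3-O-isopropylidene-4-O-(tert-butyldimethylsilyl)-D-ribonic acid, via potassium hydroxy-carboxylate 8 (not isolated), via bis-silyl derivative 9 (not isolated)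
Conditions: KOH (1.0 equiv), THF–H2O, 0 °C; evaporate, dry; TBSOTf (2.3 equiv), 2,6-lutidine, CH2Cl2, −78 → 0 °C; then H2O–THF, rt; pH 4 work-up
Reagents that add atoms: potassium hydroxide, [K+].[OH-]; tert-butyldimethylsilyl triflate, CC(C)(C)[Si](C)(C)OS(=O)(=O)C(F)(F)F
Why: Saponification with exactly one equivalent of hydroxide should open the activated γ-lactone without leaving base to close the chlorohydrin to an epoxide, low-temperature silyl triflate should then cap carboxylate and C4–OH faster than relactonisation, and only the labile silyl ester is hydrolysed on aqueous work-up, with no stereocentre touched.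

Step 5
Reactants: 10 5-chloro-5-deoxy-2,3-O-isopropylidene-4-O-(tert-butyldimethylsilyl)-D-ribonic acid; 5 (S)-2-tert-butyl-5-methylene-1,3-dioxolan-4-one
Product: 13 3-O-TBS-4,5-O-isopropylidene-quinic acid 1-O/carboxyl (S)-pivalaldehyde acylal (spiro-dioxolanone), via cesium carboxylate 11 (not isolated), via open-chain cesium enolate 12 (not isolated)
Conditions: Cs2CO3 (0.5 equiv), MeOH, evaporate, dry; then 5 (1.2 equiv), 2,4,5,6-tetra(carbazol-9-yl)isophthalonitrile (4CzIPN, 2 mol%), 4 Å MS, degassed DMF, blue LEDs (450 nm), rt
Reagents that add atoms: none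
Why: The excited photocatalyst should oxidise carboxylate 11, loss of CO2 gives the nucleophilic C5 dioxolan-4-yl radical, this adds to the CH2 terminus (C6) of captodative alkene 5, and the resulting C1 radical is reduced by the photocatalyst radical anion to enolate 12, which displaces the C2 chloride. The closest known reaction type is the photoredox decarboxylative radical addition–polar cyclisation cascade (radical–polar crossover after a Giese addition), arranged here as a formal [4+2] annulation with the leaving group on the acid partner. The cyclohexane closes by 6-exo-tet C-alkylation of an exocyclic enolate through a chair in which the trans-fused dioxolane is diequatorial. C5 is controlled by the acetonide ring, because the radical is attacked anti to its C4 substituent and so gives the trans-dioxolane (the 4,5-trans diol); C1 is controlled by the tert-butyl acetal centre, because the enolate is alkylated on the face anti to tert-butyl (self-regeneration of stereocentres principle), which places the carboxyl carbon cis to O5. The step needs ring closure to beat enolate protonation and carboxylate O-alkylation, which the aprotic medium with preformed salt, a primary chloride inert to carboxylate but not to the enolate, and the O3 silyl ether (no epoxide formation) should secure. C3 and C4 come unchanged from D-ribonolactone.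

Step 6
Reactants: 13 3-O-TBS-4,5-O-isopropylidene-quinic acid 1-O/carboxyl (S)-pivalaldehyde acylal
Product: 14 3-O-TBS-quinic acid 1-O/carboxyl (S)-pivalaldehyde acylal (free 4,5-diol)
Conditions: AcOH–H2O (4:1), rt
Reagents that add atoms: none
Why: Acid-catalysed ketal hydrolysis should cleave the strained trans-fused acetonide selectively, the secondary silyl ether and the hindered acylal being stable to aqueous acetic acid at room temperature.

Step 7
Reactants: 14 3-O-TBS-quinic acid 1-O/carboxyl (S)-pivalaldehyde acylal; 15 (E)-4-acetoxycinnamic acid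
Product: 17 3-O-TBS-4,5-bis-O-[(E)-4-acetoxycinnamoyl]quinic acid 1-O/carboxyl (S)-pivalaldehyde acylal, via (E)-4-acetoxycinnamoyl chloride 16 (not isolated)
Conditions: 15 (2.6 equiv), (COCl)2, DMF (cat.), CH2Cl2, 0 °C → rt, evaporate; then 14, pyridine, 4-(dimethylamino)pyridine (cat.), CH2Cl2, 0 °C → rt
Reagents that add atoms: none
Why: Acid chloride formation and nucleophile-catalysed acylation should esterify both equatorial hydroxyls while the axial C3 oxygen stays silylated, so the acylation pattern is fixed by the protecting groups and no stereocentre is touched.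

Step 8
Reactants: 17 3-O-TBS-4,5-bis-O-[(E)-4-acetoxycinnamoyl]quinic acid 1-O/carboxyl (S)-pivalaldehyde acylal
Product: 18 target
Conditions: 2 M aq. HCl–THF (1:3), rt → 40 °C
Reagents that add atoms: none
Why: Aqueous acid should hydrolyse in one pot the two aryl acetates, the silyl ether and the acid-labile acylal (releasing 1-OH and CO2H together), while the cinnamoyl esters and all stereocentres survive because acyl migration is slow at low pH.

Compound list
1 | (S)-lactic acid | C[C@H](O)C(=O)O | starting material
2 | pivalaldehyde | CC(C)(C)C=O | starting material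
3 | (2S,5S)-2-tert-butyl-5-methyl-1,3-dioxolan-4-one (tert-butyl cis to methyl) | CC(C)(C)[C@H]1O[C@@H](C)C(=O)O1 | intermediate
4 | (2R,5R)-5-bromo-2-tert-butyl-5-methyl-1,3-dioxolan-4-one (bromine trans to tert-butyl) | CC(C)(C)[C@H]1O[C@@](Br)(C)C(=O)O1 | intermediate
5 | (S)-2-tert-butyl-5-methylene-1,3-dioxolan-4-one | CC(C)(C)[C@H]1OC(=C)C(=O)O1 | intermediate
6 | 2,3-O-isopropylidene-D-ribono-1,4-lactone | O=C1[C@@H]2OC(C)(C)O[C@@H]2[C@@H](CO)O1 | starting material
7 | 5-chloro-5-deoxy-2,3-O-isopropylidene-D-ribono-1,4-lactone | O=C1[C@@H]2OC(C)(C)O[C@@H]2[C@@H](CCl)O1 | intermediate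
8 | potassium 5-chloro-5-deoxy-2,3-O-isopropylidene-D-ribonate (free 4-OH) | [K+].[O-]C(=O)[C@@H]1OC(C)(C)O[C@@H]1[C@H](O)CCl | intermediate
9 | tert-butyldimethylsilyl 5-chloro-5-deoxy-2,3-O-isopropylidene-4-O-(tert-butyldimethylsilyl)-D-ribonate | CC(C)(C)[Si](C)(C)OC(=O)[C@@H]1OC(C)(C)O[C@@H]1[C@H](O[Si](C)(C)C(C)(C)C)CCl | intermediate
10 | 5-chloro-5-deoxy-2,3-O-isopropylidene-4-O-(tert-butyldimethylsilyl)-D-ribonic acid | OC(=O)[C@@H]1OC(C)(C)O[C@@H]1[C@H](O[Si](C)(C)C(C)(C)C)CCl | intermediate
11 | cesium salt of acid 10 | [Cs+].[O-]C(=O)[C@@H]1OC(C)(C)O[C@@H]1[C@H](O[Si](C)(C)C(C)(C)C)CCl | intermediate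
12 | open-chain cesium enolate: (S)-2-tert-butyl-dioxolanone enolate carrying at C5 the CH2 link to a trans-4,5-disubstituted 2,2-dimethyl-1,3-dioxolane with the (S)-1-silyloxy-2-chloroethyl side chain | [Cs+].[O-]C1=C(C[C@H]2OC(C)(C)O[C@@H]2[C@H](O[Si](C)(C)C(C)(C)C)CCl)O[C@@H](O1)C(C)(C)C | intermediate
13 | 3-O-TBS-4,5-O-isopropylidene-quinic acid with 1-OH and CO2H tied as the (S)-pivalaldehyde acylal (spiro-dioxolanone; tert-butyl cis to C6 and trans to C2; ring stereocentres as in (−)-quinic acid) | CC1(C)O[C@@H]2[C@H](O[Si](C)(C)C(C)(C)C)C[C@]3(O[C@@H](OC3=O)C(C)(C)C)C[C@H]2O1 | intermediate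
14 | 3-O-TBS-quinic acid 1-O/carboxyl (S)-pivalaldehyde acylal (4-OH and 5-OH free, trans) | O[C@@H]1[C@H](O[Si](C)(C)C(C)(C)C)C[C@]2(O[C@@H](OC2=O)C(C)(C)C)C[C@H]1O | intermediate
15 | (E)-4-acetoxycinnamic acid | CC(=O)Oc1ccc(/C=C/C(=O)O)cc1 | starting material
16 | (E)-4-acetoxycinnamoyl chloride | CC(=O)Oc1ccc(/C=C/C(=O)Cl)cc1 | intermediate
17 | 3-O-TBS-4,5-bis-O-[(E)-4-acetoxycinnamoyl]quinic acid 1-O/carboxyl (S)-pivalaldehyde acylal | O=C(/C=C/c1ccc(OC(C)=O)cc1)O[C@@H]1[C@H](O[Si](C)(C)C(C)(C)C)C[C@]2(O[C@@H](OC2=O)C(C)(C)C)C[C@H]1OC(=O)/C=C/c1ccc(OC(C)=O)cc1 | intermediate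
18 | target | O=C(/C=C/c1ccc(O)cc1)O[C@@H]1[C@H](O)C[C@@](O)(C(=O)O)C[C@H]1OC(=O)/C=C/c1ccc(O)cc1 | target

Total step count: 8. Longest linear sequence: 6 steps (6 → 7 → 10 → 13 → 14 → 17 → 18; the branch from 1 is equally long).

Steps most likely to fail

Step 5. Protonation of enolate 12, or its Michael addition to a second molecule of 5, may outrun the six-membered ring closure, and the carboxylate may lactonise onto the chloride before it is oxidised. The fallback sets out from 10 and 5 and comes back at 13. The decarboxylative Giese addition is run deliberately under protic conditions (same photocatalyst, K2HPO4, DMF–H2O, blue LEDs), which should give the open-chain chloro dioxolanone F1, protonated anti to tert-butyl. The enolate is then regenerated with KN(SiMe3)2 in THF at −78 °C and allowed to alkylate intramolecularly on warming to 0 °C. This is the classical alkylation of such acylal enolates anti to tert-butyl and should give 13.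

Step 4. The chlorohydrin may close to the epoxide under a local excess of hydroxide, or the hydroxy carboxylate may relactonise to 7 before both oxygens are silylated. The fallback sets out from 7 and comes back at 10. After the same saponification, carboxylate 8 is alkylated with allyl bromide in DMF at 0 °C to the allyl ester F2. Its free C4–OH is silylated (TBSOTf, 2,6-lutidine, −78 °C) to the silyl ether F3, and the acid is released with Pd(PPh3)4 and morpholine in THF.

Step 8. Slow hydrolysis of the aryl acetates and of the hindered acylal may force long exposure to acid, with acyl migration from O4 to O3 or partial loss of the cinnamoyl esters. The fallback sets out from 17 and comes back at 18. The phenolic acetates are first removed chemoselectively by transesterification (NH4OAc, MeOH–H2O, rt) to give the bis-phenol F4, which still carries the silyl ether and the acylal. A short treatment with TFA–H2O (9:1) at rt then cleaves both acid-labile groups.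

Further compounds
F1 | step 5 | (2S,5S)-2-tert-butyl-5-{[(4R,5S)-5-((S)-1-(tert-butyldimethylsilyloxy)-2-chloroethyl)-2,2-dimethyl-1,3-dioxolan-4-yl]methyl}-1,3-dioxolan-4-one (open-chain Giese adduct, side chain cis to tert-butyl, dioxolane trans) | CC(C)(C)[C@H]1O[C@@H](C[C@H]2OC(C)(C)O[C@@H]2[C@H](O[Si](C)(C)C(C)(C)C)CCl)C(=O)O1
F2 | step 4 | allyl 5-chloro-5-deoxy-2,3-O-isopropylidene-D-ribonate | C=CCOC(=O)[C@@H]1OC(C)(C)O[C@@H]1[C@H](O)CCl
F3 | step 4 | allyl 5-chloro-5-deoxy-2,3-O-isopropylidene-4-O-(tert-butyldimethylsilyl)-D-ribonate | C=CCOC(=O)[C@@H]1OC(C)(C)O[C@@H]1[C@H](O[Si](C)(C)C(C)(C)C)CCl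
F4 | step 8 | 3-O-TBS derivative of the target as its 1-O/carboxyl (S)-pivalaldehyde acylal | O=C(/C=C/c1ccc(O)cc1)O[C@@H]1[C@H](O[Si](C)(C)C(C)(C)C)C[C@]2(O[C@@H](OC2=O)C(C)(C)C)C[C@H]1OC(=O)/C=C/c1ccc(O)cc1
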